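Slowness is what you buy when you cool a flask, and the question is how much of the chains it saves.

    initiator → 2 initiating radical (k1 = 0.0019 s⁻¹, Ea1 = 106 kJ mol⁻¹)
    free monomer + initiating radical → growing radical + monomer in chains (k2 = 1.5 × 10⁷ M⁻¹ s⁻¹, Ea2 = 19.0 kJ mol⁻¹)
    free monomer + growing radical → monomer in chains + growing radical, rate k3*[growing radical]*[free monomer] (k3 = 1.2 × 10⁶ M⁻¹ s⁻¹, Ea3 = 26.0 kJ mol⁻¹)
    2 growing radical → dead chain (k4 = 1.3 × 10⁹ M⁻¹ s⁻¹, Ea4 = 11.0 kJ mol⁻¹)
    2 free monomer → self-condensation product (k5 = 13 M⁻¹ s⁻¹, Ea5 = 44.0 kJ mol⁻¹)
    monomer in chains → over-reaction product (k6 = 0.016 s⁻¹, Ea6 = 97.0 kJ mol⁻¹)
    (constants at 100 °C)

in all of them: free monomer 0.0050 M; initiator 2.5 mol%; time 80 s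
- autumn: temperature 100 °C
- winter: temperature 60 °C
- spring: temperature 80 °C
- dawn: at 60 °C until 40 s, from then on at 100 °C

- a species is counted by the free monomer in it: one self-condensation product counts as two
- for a step with 2 of a species take k times the square, and two of it per event
- the list of constants is for 100 °C, to be carried to other temperatures by the activation energies

- the best flask by share of monomer in chains in all that became monomer in chains or over-reaction product; "all alike" if 1.5 percentage points covers them all (autumn / winter / spring / dawn / all alike)
- share of monomer in chains in all that became monomer in chains or over-reaction product, autumn
- share of monomer in chains in all that became monomer in chains or over-reaction product, winter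
- share of monomer in chains in all that became monomer in chains or over-reaction product, spring
- share of monomer in chains in all that became monomer in chains or over-reaction product, dawn

**The decision.** You must choose the temperature of the next run and leave the charges as they stand. The share asked for counts what survives in the chains. Over-reaction is first order in c(monomer in chains), so its loss needs no partner. You should therefore work with the fraction left and not with the fraction made.

**The cold constant.** The self-condensation step speeds up by 5.5 from the coldest flask to the hottest. Between two temperatures, the factor of one step is the factor of another raised to the ratio of their activation energies. So over-reaction speeds up by 42.7, and its constant in the cold is 3.75 × 10⁻⁴ s⁻¹.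

**The floor.** Multiply the over-reaction constant by the time spent at it, add up over the run, and take the exponential of minus that sum. For winter the sum is 0.0300, which gives 97.0%. This is the survival floor, the fraction left of a unit that entered the chains at the start. A unit made later has had less time to go, so the share lies above the floor.

**The other flasks.** Autumn has a sum of 1.28, so its floor is 27.8%. Dawn has 0.655, so its floor is 51.9%. Nearly all of that sum comes from its hot half. My reckoning stops here, because I do not reckon when the units are made. Still, winter has a higher floor than autumn or dawn, so I would run the next flask cold and add no hot finish.

**The forecast.** It names winter and gives 41% for autumn, 98.5% for winter, 87% for spring and 65% for dawn. Its ground is that “the chains barely degrade in the cold flask”. These are shares, and mine are floors, so they are different numbers. Its values for autumn, winter and dawn stand above my floors.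

**The run.** The best flask is winter, with 98.3%, against 86.9% for spring, 65.1% for dawn and 41.3% for autumn. In autumn at 80.0 s, monomer in chains is made at 0.422 of the rate at which it is used up. Fractions left multiply, so winter's floor of 97.0% carried to 800 s becomes 74.1%. At that time the share in winter stands above it, at 80.2%.

Its constants were chosen freely; the flask was simulated.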